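**Retrosynthetic overview**

1. The target is 2,5-dihydroxy-3-[(14E)-nonadec-14-en-1-yl]-1,4-benzoquinone (side chain numbered C1'–C19' from the ring); its C=O/OH pattern is released at the end by hydrolysis of a quinone bisketal.
2. The key disconnection is C7'–C8', giving two carboxylic acids: 8-(2,3,5,6-tetramethoxyphenyl)octanoic acid (11) and (8E)-tridec-8-enoic acid (5). They are joined by a mixed Kolbe anodic decarboxylative radical coupling, run in the same cell directly after anodic oxidation of the arene to the quinone bisketal.
3. Enabling feature: C7' and C8' are unactivated CH2 groups of a linear tether, five CH2 from the C14'=C15' alkene and six CH2 from the ring, so both primary radicals have no cyclisation or fragmentation path. The ring is a 1,2,4,5-tetraoxygenated benzene whose para-related O-bearing carbons are oxidised below the carboxylate discharge potential; it is mirror-symmetric through C3–C6, so only one bisketal can form.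
4. Acid 5 comes from hex-1-yne and 7-bromoheptanoic acid (acetylide alkylation, then Li/NH3 to set 14E). Acid 11 comes from 1,2,4,5-tetramethoxybenzene (lithiation/alkylation with 1,7-dibromoheptane, then Grignard carboxylation).
5. No ring is formed in the route: the only ring is bought as the benzene ring of 6 and is raised to the quinone oxidation level in step 5.

Key step: step 5

Assumption: 1,2,4,5-tetramethoxybenzene (6) is taken as a catalogue compound; carboxylic acids are written in their neutral form although they are handled as salts in the flask.

**Route**

Step 1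
Reactants: 1 hex-1-yne; 2 7-bromoheptanoic acid
Product: 4 tridec-8-ynoic acid, via hex-1-ynyllithium 3 (not isolated)
Conditions: 1 (2.3 equiv), n-BuLi (2.2 equiv), THF, −78 → 0 °C; then 2 (1.0 equiv), THF/HMPA (or DMPU), 0 °C → rt; aq. HCl
Reagents that add atoms: none
Why: Acetylide alkylation (SN2 of a lithium acetylide on a primary bromide) in which the first equivalent of 3 only deprotonates the acid, the carboxylate is inert to the acetylide, and the polar cosolvent keeps the lithium bromocarboxylate reactive.

Step 2
Reactants: 4 tridec-8-ynoic acid
Product: 5 (8E)-tridec-8-enoic acid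
Conditions: Li (5 equiv), NH3(l)/THF, −33 °C; solid NH4Cl; aq. HCl
Reagents that add atoms: none
Why: Dissolving-metal reduction of an internal alkyne, in which the vinyl radical anion/vinyl anion adopts the trans geometry before protonation so that the C8=C9 bond should be set E, while the lithium carboxylate is not reduced.

Step 3
Reactants: 6 1,2,4,5-tetramethoxybenzene; 7 1,7-dibromoheptane
Product: 9 3-(7-bromoheptyl)-1,2,4,5-tetramethoxybenzene, via aryllithium 8 (not isolated)
Conditions: n-BuLi (1.05 equiv), THF, 0 °C → rt; then 7 (3 equiv), HMPA (or DMPU), −40 °C → rt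
Reagents that add atoms: none
Why: Directed ortho-lithiation at the ring C–H flanked by two methoxy groups followed by SN2 alkylation of the aryllithium with a primary bromide, the excess of dibromide suppressing double arylation and monolithiation leaving the second ring C–H untouched.

Step 4
Reactants: 9 3-(7-bromoheptyl)-1,2,4,5-tetramethoxybenzene
Product: 11 8-(2,3,5,6-tetramethoxyphenyl)octanoic acid, via Grignard reagent 10 (not isolated)
Conditions: Mg, cat. I2, THF, 40 °C; CO2 (dry ice), −40 °C → rt; aq. HCl
Reagents that add atoms: carbon dioxide, O=C=O
Why: Grignard formation from the primary bromide and Grignard carboxylation with CO2, to both of which the aryl methyl ethers are inert.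

Step 5
Reactants: 11 8-(2,3,5,6-tetramethoxyphenyl)octanoic acid; 5 (8E)-tridec-8-enoic acid
Product: 13 2,3,3,5,6,6-hexamethoxy-1-[(14E)-nonadec-14-en-1-yl]cyclohexa-1,4-diene, via bisketal acid 12 (not isolated)
Conditions: undivided cell, smooth Pt anode, stainless-steel cathode, MeOH; (i) 11 (1.0 equiv), KOH (1.3 equiv), 20 mA cm−2, 0–5 °C, ca. 3 F mol−1; (ii) add 5 (4 equiv), 0.3 A cm−2, 35–40 °C, until the solution turns alkaline; NaHCO3 work-up, Et3N-deactivated SiO2
Reagents that add atoms: methanol, CO
Why: Proposed new method: at low current density in basic methanol the electron-rich arene of 11 should be oxidised first (two one-electron oxidations, each followed by ipso-attack of methoxide at the para-related methoxy-bearing carbons) to bisketal 12, after which the higher current density on platinum in the partly neutralised acid mixture switches the anode to carboxylate discharge, so that 12 and 5 lose CO2 to the primary radicals at C7' and C8', which combine at the anode surface to the C7'–C8' bond. The closest known reaction types are the anodic bisketalisation of 1,4-dimethoxyarenes and the mixed Kolbe coupling of two different alkanoic acids, here run one after the other in one cell on one substrate. No ring is closed and no stereocentre is formed; the 14E alkene should pass unchanged because it lies five methylene groups from the radical carbon, beyond the reach of 5-exo or 6-exo cyclisation, and the steel cathode avoids its cathodic hydrogenation. The selectivities needed are arene oxidation before carboxylate discharge (secured by the markedly lower oxidation potential of the tetramethoxyarene and the low current density of stage i), nuclear addition instead of benzylic substitution (secured by the basic medium), cross- over homo-coupling (secured by the excess of acid 5, whose symmetrical dimer is a hydrocarbon removed on the column) and radical coupling instead of Hofer–Moest cation formation (secured by smooth platinum, high current density, a weakly acidic medium and unbranched primary radicals without α-heteroatoms). The bisketal is the form chosen to cross the Kolbe stage because it is no longer aromatic, is stable in weakly acidic to alkaline methanol and is not reducible at the cathode, whereas a free quinone would be.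

Step 6
Reactants: 13 2,3,3,5,6,6-hexamethoxy-1-[(14E)-nonadec-14-en-1-yl]cyclohexa-1,4-diene
Product: 15 2,5-dihydroxy-3-[(14E)-nonadec-14-en-1-yl]cyclohexa-2,5-diene-1,4-dione, via dimethoxyquinone 14 (not isolated)
Conditions: 1 M HCl, THF, rt; then 2 M NaOH, EtOH, 50 °C (Ar); then 2 M HCl to pH 1
Reagents that add atoms: water, O; sodium hydroxide, [Na+].[OH-]
Why: Acid-catalysed ketal hydrolysis releases the two quinone carbonyls and the resulting vinylogous methyl esters are then cleaved by hydroxide through conjugate addition–elimination (vinylogous ester saponification), neither stage touching the remote E-alkene.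

**Compound list**

1 | hex-1-yne | C#CCCCC | starting material
2 | 7-bromoheptanoic acid | OC(=O)CCCCCCBr | starting material
3 | hex-1-yn-1-yllithium | [Li]C#CCCCC | intermediate
4 | tridec-8-ynoic acid | CCCCC#CCCCCCCC(=O)O | intermediate
5 | (8E)-tridec-8-enoic acid | CCCC/C=C/CCCCCCC(=O)O | intermediate
6 | 1,2,4,5-tetramethoxybenzene | COc1cc(OC)c(OC)cc1OC | starting material
7 | 1,7-dibromoheptane | BrCCCCCCCBr | starting material
8 | (2,3,5,6-tetramethoxyphenyl)lithium | [Li]c1c(OC)c(OC)cc(OC)c1OC | intermediate
9 | 3-(7-bromoheptyl)-1,2,4,5-tetramethoxybenzene | BrCCCCCCCc1c(OC)c(OC)cc(OC)c1OC | intermediate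
10 | [7-(2,3,5,6-tetramethoxyphenyl)heptyl]magnesium bromide | Br[Mg]CCCCCCCc1c(OC)c(OC)cc(OC)c1OC | intermediate
11 | 8-(2,3,5,6-tetramethoxyphenyl)octanoic acid | OC(=O)CCCCCCCc1c(OC)c(OC)cc(OC)c1OC | intermediate
12 | 8-(2,3,3,5,6,6-hexamethoxycyclohexa-1,4-dien-1-yl)octanoic acid | OC(=O)CCCCCCCC1=C(OC)C(OC)(OC)C=C(OC)C1(OC)OC | intermediate
13 | 2,3,3,5,6,6-hexamethoxy-1-[(14E)-nonadec-14-en-1-yl]cyclohexa-1,4-diene | CCCC/C=C/CCCCCCCCCCCCCC1=C(OC)C(OC)(OC)C=C(OC)C1(OC)OC | intermediate
14 | 2,5-dimethoxy-3-[(14E)-nonadec-14-en-1-yl]cyclohexa-2,5-diene-1,4-dione | CCCC/C=C/CCCCCCCCCCCCCC1=C(OC)C(=O)C=C(OC)C1=O | intermediate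
15 | 2,5-dihydroxy-3-[(14E)-nonadec-14-en-1-yl]cyclohexa-2,5-diene-1,4-dione | CCCC/C=C/CCCCCCCCCCCCCC1=C(O)C(=O)C=C(O)C1=O | target

**Step count and risks**

Total step count: 6. Longest linear sequence: 4 steps (6 → 9 → 11 → 13 → 15, or equally 1 → 4 → 5 → 13 → 15).

Steps most likely to fail:

Step 5 (proposed new method). The enol-ether double bonds of the bisketal may be over-oxidised during the high-potential Kolbe stage. The anode may also passivate, or the reaction may drift to the two-electron (cation) pathway so that methyl ethers and alkenes form instead of the coupled chain. The fallback uses known chemistry and sets out from acid 5 and from Grignard reagent 10 (made from 9 as in step 4). Acid 5 would be condensed with N-hydroxyphthalimide (N,N'-diisopropylcarbodiimide, cat. DMAP, CH2Cl2) to the redox-active ester 1,3-dioxoisoindolin-2-yl (8E)-tridec-8-enoate F1. Reagent 10 would be transmetalated with ZnCl2 (0.5 equiv, THF) to bis[7-(2,3,5,6-tetramethoxyphenyl)heptyl]zinc F2. Nickel-catalysed decarboxylative alkyl–alkyl Negishi-type coupling of F1 with F2 (NiCl2·glyme, 2,2'-bipyridine ligand, THF/DMF, rt) should form the same C7'–C8' bond and give 3-[(14E)-nonadec-14-en-1-yl]-1,2,4,5-tetramethoxybenzene F3; one alkyl group of F2 is transferred and the other returns as the heptyl arene on protic work-up. Oxidative demethylation of F3 with ceric ammonium nitrate (MeCN/H2O, 0 °C) should give dimethoxyquinone 14, where the route is rejoined at the hydroxide stage of step 6.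

Step 3. The aryllithium may act as a base on the dibromide (E2), substitution may occur at both ends of the dibromide, or lithiation may be incomplete. The fallback sets out from aryllithium 8 (from 6) and replaces steps 3 and 4. Quenching 8 with I2 should give 3-iodo-1,2,4,5-tetramethoxybenzene F4. Commercial ethyl 8-bromooctanoate would be converted with zinc dust/LiCl (THF) into (8-ethoxy-8-oxooctyl)zinc bromide F5. Negishi coupling of F4 with F5 (Pd(OAc)2/SPhos, THF, 50 °C) should give ethyl 8-(2,3,5,6-tetramethoxyphenyl)octanoate F6. Saponification (LiOH, THF/H2O; HCl) returns to the route at acid 11.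

Step 1. Substitution on the poorly soluble lithium bromocarboxylate may be slow, with competing elimination and loss of the acetylide by proton transfer. The fallback sets out from hex-1-ynyllithium 3 (from 1) and removes the carboxylate from the alkylation. Reaction of 3 with an excess of commercial 1,6-dibromohexane (THF/DMPU, −20 °C → rt) should give 12-bromododec-5-yne F7. Magnesium in THF converts F7 into dodec-7-yn-1-ylmagnesium bromide F8. Carboxylation (CO2, then aq. HCl) returns to the route at acid 4.

**Further compounds**

F1 | step 5 | 1,3-dioxoisoindolin-2-yl (8E)-tridec-8-enoate | CCCC/C=C/CCCCCCC(=O)ON1C(=O)c2ccccc2C1=O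
F2 | step 5 | bis[7-(2,3,5,6-tetramethoxyphenyl)heptyl]zinc | COc1cc(OC)c(OC)c(CCCCCCC[Zn]CCCCCCCc2c(OC)c(OC)cc(OC)c2OC)c1OC
F3 | step 5 | 3-[(14E)-nonadec-14-en-1-yl]-1,2,4,5-tetramethoxybenzene | CCCC/C=C/CCCCCCCCCCCCCc1c(OC)c(OC)cc(OC)c1OC
F4 | step 3 | 3-iodo-1,2,4,5-tetramethoxybenzene | Ic1c(OC)c(OC)cc(OC)c1OC
F5 | step 3 | (8-ethoxy-8-oxooctyl)zinc bromide | CCOC(=O)CCCCCCC[Zn]Br
F6 | step 3 | ethyl 8-(2,3,5,6-tetramethoxyphenyl)octanoate | CCOC(=O)CCCCCCCc1c(OC)c(OC)cc(OC)c1OC
F7 | step 1 | 12-bromododec-5-yne | CCCCC#CCCCCCCBr
F8 | step 1 | dodec-7-yn-1-ylmagnesium bromide | CCCCC#CCCCCCC[Mg]Br
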